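Slowness is the first thing these readings show: the substrate falls over tens of minutes, while the dosing lasts 3.0 min.

| setting | north | north-west | south-east | Wednesday's | Saturday's | Friday's | Sunday's | Tuesday's |
|---|---|---|---|---|---|---|---|---|
| substrate | 0.050 M | 0.025 M | 0.038 M | 0.050 M (fed, over 3.0 min) | 0.050 M | 0.050 M | 0.050 M (fed, over 3.0 min) | 0.050 M |
| partner | 1.1 equiv | 1.1 equiv | 1.1 equiv | 1.10 equiv | 1.10 equiv (fed, over 3.0 min) | 1.10 equiv (in portions, 4, over 3.0 min) | 1.10 equiv | 1.10 equiv |
| free catalyst | 0.1 mol% | 0.1 mol% | 0.1 mol% | 0.1 mol% | 0.1 mol% | 0.1 mol% | 0.1 mol% | 0.1 mol% |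
| temperature | 45 °C | 60 °C | 45 °C | 60 °C | 60 °C | 60 °C |  |  |
| remark | run made earlier | run made earlier | run made earlier | all else is in the flask from the start; the feed brings no volume worth counting | all else is in the flask from the start; the feed brings no volume worth counting | first portion at the start, last at 3.0 min | the addition at 30 °C, then warmed to 60 °C; the feed brings no volume worth counting | everything together at the start at 30 °C, warmed to 60 °C at 3.0 min |
| time |  |  |  | 15 min | 15 min | 15 min | 15 min | 15 min |

| run | time / min | target / % | substrate / % |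
|---|---|---|---|
| north | 3.00 | 18 | 81 |
| north | 4.00 | 19 | 81 |
| north | 6.00 | 24 | 67 |
| north | 10.0 | 34 | 56 |
| north | 20.0 | 30 | 35 |
| north | 30.0 | 29 | 20 |
| north-west | 1.00 | 4 | 96 |
| north-west | 3.00 | 9 | 83 |
| north-west | 5.00 | 9 | 80 |
| north-west | 8.00 | 14 | 68 |
| north-west | 12.0 | 16 | 57 |
| north-west | 15.0 | 16 | 53 |
| south-east | 3.00 | 12 | 83 |
| south-east | 4.00 | 17 | 80 |
| south-east | 6.00 | 20 | 76 |
| south-east | 10.0 | 30 | 60 |
| south-east | 20.0 | 29 | 38 |
| south-east | 30.0 | 26 | 23 |

(standard deviation of a reading: 1.5 percentage points)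

* the best flask by amount of target, in percent of the substrate charged; "all alike" if 1.5 percentage points covers them all (Wednesday's / Saturday's / Friday's / Sunday's / Tuesday's / all alike)
* amount of target at the end, in percent of the substrate charged, Wednesday's
* amount of target at the end, in percent of the substrate charged, Saturday's
* amount of target at the end, in percent of the substrate charged, Friday's
* amount of target at the end, in percent of the substrate charged, Sunday's
* amount of target at the end, in percent of the substrate charged, Tuesday's

I treat the fall of the substrate as pseudo-first-order, with one time constant, its life. The north run reads 18.6 min and the north-west run 23.6 min. No run stands at 60 °C with 0.050 M, so I take the shorter life, which makes delay cost more.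

The other time is lateness. Charge spread evenly over the dosing, whether steady or in equal portions, arrives on average 1.50 min after the start, and that holds for Wednesday's, Saturday's and Friday's. I count the cold minutes of Sunday's and Tuesday's as lost, which makes those two 3.0 min late, so the gap between the groups is again 1.50 min.

To turn reacted substrate into target I use the target share, the target standing per substrate reacted, read from the last north-west reading:

share = 34.0%

lateness / life = 0.0805

substrate left, Wednesday's = 48.5%

spread = share × left × lateness / life = 1.3 percentage points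

That spread is smaller than the margin of 1.5 points, so I call the flasks alike.

The forecast gives all alike, with 24%, 22%, 22.5%, 25% and 25%, for “The differences therefore sit within the scatter”.

The flasks give all alike: 23.7%, 23.7%, 23.7%, 23.3% and 23.3%.

    partner + free catalyst ⇌ catalyst intermediate A (K = 8.60 M⁻¹, k = 400 M⁻¹ s⁻¹, Ea = 43.0 kJ mol⁻¹, ΔH = −23.0 kJ mol⁻¹)
    substrate + catalyst intermediate A ⇌ catalyst intermediate B (K = 23.0 M⁻¹, k = 7800 M⁻¹ s⁻¹, Ea = 43.0 kJ mol⁻¹, ΔH = −65.0 kJ mol⁻¹)
    target ⇌ isomer of the product (K = 2.00, k = 0.00610 s⁻¹, Ea = 94.0 kJ mol⁻¹, ΔH = −41.0 kJ mol⁻¹)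
    catalyst intermediate C ⇌ by-product + catalyst intermediate D (K = 0.0340 M, k = 57.0 s⁻¹, Ea = 74.0 kJ mol⁻¹, ΔH = −18.0 kJ mol⁻¹)
    catalyst intermediate B ⇌ catalyst intermediate C (K = 31.0, k = 12.0 s⁻¹, Ea = 64.0 kJ mol⁻¹, ΔH = 2.00 kJ mol⁻¹)
    catalyst intermediate D ⇌ free catalyst + target (K = 0.0210 M, k = 11.0 s⁻¹, Ea = 76.0 kJ mol⁻¹, ΔH = −7.00 kJ mol⁻¹)
    (constants at 60 °C)

Wednesday's and Sunday's part by 0.40 points, inside my 1.3 points. Taking away the passing of target into isomer of the product lifts Wednesday's from 23.7% to 56.0%. That passing, both ways together, relaxes with a half-life of 1.26 min, short against 15 min, and at 15.0 min Wednesday's holds 23.7% of target beside 39.9% of isomer of the product.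

For a neighbour flask, Wednesday's with 4.40 equiv of partner and 7.46% of the substrate left at the end, the share gives 31.5%. The flask gives 33.3%.

All runs come from a simulation from invented constants, noise included.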